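**Retrosynthetic overview**
1. Ring A is a non-aromatic acylphloroglucinol, a folded tetraketide. C1 bears the butanoyl group, C2 and C4 are enol carbons, C3 carries the bridge CH2, C5 is CMe2 and C6 is the ring carbonyl. Cutting C1–C6 gives an open 3,5,7-trioxo ester whose ester sits on the quaternary C5 and cannot enolise.
2. This chain, with the ring B phenols as benzyl ethers, comes from its 7-dioxolane. With the third ketone masked, C3 is the only doubly activated carbon, so the C3–CH2 bond is made by alkylating the β-diketone with a ring B benzylic bromide.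
3. The masked chain comes from the enolate of methyl 2,2-dimethyl-3-oxobutanoate (C3–C6) and the Weinreb amide of ketalised methyl 3-oxohexanoate (C2, C1, butanoyl).
4. The ring B bromide comes from 2,4,6-trihydroxytoluene by formylation (future bridge carbon), O-methylation para to the formyl group, butanoylation of the last ring C–H, benzylation, reduction and bromination.
5. Ring order: ring B is bought as the arene, and ring A is the only ring built, in the Dieckmann step. Hydrogenolysis of the two benzyl ethers ends the route.

Key step: step 12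

Remark: chain atoms carry the ring A locants (C6 ester carbon, C5 CMe2, C4 and C2 ketones, C3 between them, C1 next to the butanoyl carbonyl). Each β-dicarbonyl compound is drawn as one tautomer, and the C3 methine of the open chains is racemic and labile.

**Step 1**
Reactants: 1 2,4,6-trihydroxytoluene
Product: 3 2,4,6-trihydroxy-3-methylbenzaldehyde, via aryliminium chloride 2 (not isolated)
Conditions: POCl3 (1.1 equiv), DMF (1.2 equiv), EtOAc, 0 °C → rt; then H2O, 50 °C
Reagents that add atoms: N,N-dimethylformamide, CN(C)C=O; water, O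
Why: Vilsmeier–Haack formylation of a very electron-rich arene whose two free positions are equivalent, so one mono-aldehyde should form, and its formyl carbon becomes the bridge CH2.

**Step 2**
Reactants: 3 2,4,6-trihydroxy-3-methylbenzaldehyde
Product: 4 2,6-dihydroxy-4-methoxy-3-methylbenzaldehyde
Conditions: Me2SO4 (1.0 equiv), K2CO3 (1.1 equiv), acetone, rt
Reagents that add atoms: dimethyl sulfate, COS(=O)(=O)OC
Why: Williamson etherification in which the two hydroxyls ortho to the formyl group are held back by hydrogen bonding to its oxygen, so the more acidic para hydroxyl should be ionised and methylated, which places OMe para to the future bridge.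

**Step 3**
Reactants: 4 2,6-dihydroxy-4-methoxy-3-methylbenzaldehyde; 5 butanoyl chloride
Product: 6 3-butanoyl-2,6-dihydroxy-4-methoxy-5-methylbenzaldehyde
Conditions: AlCl3 (3.5 equiv), CH2Cl2–MeNO2, 0 °C → rt; then ice, 1 M HCl
Reagents that add atoms: none
Why: Friedel–Crafts acylation at the only remaining ring C–H, which has two oxygens ortho and one para, follows the pattern of the second C-acylation in diacylphloroglucinol preparations, and the mild AlCl3–MeNO2 complex is chosen to spare the methyl ether.

**Step 4**
Reactants: 6 3-butanoyl-2,6-dihydroxy-4-methoxy-5-methylbenzaldehyde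
Product: 7 2,6-bis(benzyloxy)-3-butanoyl-4-methoxy-5-methylbenzaldehyde
Conditions: BnBr (2.5 equiv), K2CO3 (3 equiv), DMF, 60 °C
Reagents that add atoms: benzyl bromide, BrCc1ccccc1
Why: Williamson etherification of both chelated phenols in a polar aprotic solvent, which favours O- over dearomatising C-benzylation of the fully substituted ring, and the ethers later block quinone methide formation at the bridge.

**Step 5**
Reactants: 7 2,6-bis(benzyloxy)-3-butanoyl-4-methoxy-5-methylbenzaldehyde
Product: 8 1-[2,4-bis(benzyloxy)-3-(hydroxymethyl)-6-methoxy-5-methylphenyl]butan-1-one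
Conditions: NaBH4 (0.5 equiv), THF–MeOH, 0 °C
Reagents that add atoms: none
Why: Chemoselective borohydride reduction, because the aldehyde is far more electrophilic than the aryl ketone, which is twisted out of conjugation and shielded by two ortho substituents.

**Step 6**
Reactants: 8 1-[2,4-bis(benzyloxy)-3-(hydroxymethyl)-6-methoxy-5-methylphenyl]butan-1-one
Product: 9 1-[2,4-bis(benzyloxy)-3-(bromomethyl)-6-methoxy-5-methylphenyl]butan-1-one
Conditions: PBr3 (0.4 equiv), Et2O–CH2Cl2, 0 °C; used without storage
Reagents that add atoms: phosphorus tribromide, BrP(Br)Br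
Why: Bromide displaces the phosphite ester of the activated benzylic alcohol, the standard PBr3 alcohol-to-bromide conversion, and this leaves the ketone and the ethers untouched.

**Step 7**
Reactants: 10 methyl 3-oxohexanoate
Product: 11 methyl 2-(2-propyl-1,3-dioxolan-2-yl)acetate
Conditions: HOCH2CH2OH (1.5 equiv), p-TsOH·H2O (cat.), toluene, reflux, Dean–Stark trap
Reagents that add atoms: ethane-1,2-diol, OCCO
Why: Acid-catalysed ketalisation driven by azeotropic removal of water takes only the ketone carbonyl and masks the future butanoyl ketone, so C1 stays non-acidic until step 11.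

**Step 8**
Reactants: 11 methyl 2-(2-propyl-1,3-dioxolan-2-yl)acetate
Product: 12 N-methoxy-N-methyl-2-(2-propyl-1,3-dioxolan-2-yl)acetamide
Conditions: MeNH(OMe)·HCl (1.5 equiv), iPrMgCl (3.0 equiv), THF, −20 → 0 °C; aq NH4Cl
Reagents that add atoms: N,O-dimethylhydroxylamine hydrochloride, CNOC.Cl
Why: Weinreb amide formation by aminolysis of the ester with the chloromagnesium amide made in the flask, and the ketal is inert to these basic conditions.

**Step 9**
Reactants: 13 methyl 2,2-dimethyl-3-oxobutanoate; 12 N-methoxy-N-methyl-2-(2-propyl-1,3-dioxolan-2-yl)acetamide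
Product: 15 methyl 2,2-dimethyl-3,5-dioxo-6-(2-propyl-1,3-dioxolan-2-yl)hexanoate, via lithium enolate 14 (not isolated)
Conditions: LiN(iPr)2 (2.0 equiv), 13 (2.0 equiv), THF, −78 °C; then 12 (1.0 equiv), −78 → 0 °C; AcOH
Reagents that add atoms: none
Why: Claisen-type acylation of a ketone enolate by a Weinreb amide, in which 13 can enolise only toward its methyl group and the chelated tetrahedral adduct should hold until the quench, with the second equivalent of enolate covering any early release of the acidic diketone.

**Step 10**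
Reactants: 15 methyl 2,2-dimethyl-3,5-dioxo-6-(2-propyl-1,3-dioxolan-2-yl)hexanoate; 9 1-[2,4-bis(benzyloxy)-3-(bromomethyl)-6-methoxy-5-methylphenyl]butan-1-one
Product: 17 methyl 4-{[2,6-bis(benzyloxy)-3-butanoyl-4-methoxy-5-methylphenyl]methyl}-2,2-dimethyl-3,5-dioxo-6-(2-propyl-1,3-dioxolan-2-yl)hexanoate (racemic), via sodium diketonate 16 (not isolated)
Conditions: NaH (1.05 equiv), THF, 0 °C; then 9, 0 °C → rt
Reagents that add atoms: none
Why: C-alkylation of a β-diketone enolate with a soft benzylic bromide, where one equivalent of NaH ionises only C3 and never touches the enolisable ring B ketone, and the new methine forms as a labile racemate of no consequence.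

**Step 11**
Reactants: 17 methyl 4-{[2,6-bis(benzyloxy)-3-butanoyl-4-methoxy-5-methylphenyl]methyl}-2,2-dimethyl-3,5-dioxo-6-(2-propyl-1,3-dioxolan-2-yl)hexanoate
Product: 18 methyl 4-{[2,6-bis(benzyloxy)-3-butanoyl-4-methoxy-5-methylphenyl]methyl}-2,2-dimethyl-3,5,7-trioxodecanoate (racemic)
Conditions: 2 M HCl aq, THF, rt
Reagents that add atoms: water, O
Why: Mild acid hydrolysis of the ketal frees the third ketone, the benzyl ethers and the hindered methyl ester should survive, and the blocked phenols cannot close onto the chain carbonyls to give chromenes.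

**Step 12**
Reactants: 18 methyl 4-{[2,6-bis(benzyloxy)-3-butanoyl-4-methoxy-5-methylphenyl]methyl}-2,2-dimethyl-3,5,7-trioxodecanoate
Product: 20 2-butanoyl-4-{[2,6-bis(benzyloxy)-3-butanoyl-4-methoxy-5-methylphenyl]methyl}-3,5-dihydroxy-6,6-dimethylcyclohexa-2,4-dien-1-one (aspidin dibenzyl ether), via disodium trione enolate 19 (not isolated)
Conditions: NaOMe (3 equiv), MeOH–THF, 0 → 50 °C; then 1 M HCl, 0 °C
Reagents that add atoms: none
Why: NaOMe ionises the C1 methylene, the most acidic C–H of 18 because it lies between the C2 ketone and the butanoyl ketone, this enolate adds through carbon to the ester carbonyl C6, and loss of methoxide forms the C1–C6 bond, after which double deprotonation to 19 pulls all equilibria forward. The closest known reaction type is the Dieckmann-type Claisen cyclisation of 3,5-dioxo and 3,5,7-trioxo esters to cyclohexane-1,3,5-triones and acylphloroglucinols. Ring A, the only ring formed, closes in a 6-exo-trig mode at the ester carbonyl, helped by the gem-dimethyl group at C5, which favours the folded conformer and keeps the ester from enolising. No stereocentre is created, and the labile racemic methine C3 ends as an sp2 enol carbon. The step needs C- over O-acylation and C1 over C3 as nucleophile: attack from C3 would give a four-membered ring, the enol lactone from the C2 oxygen is reopened by methoxide, the methoxide/methyl ester pair makes transesterification degenerate, and only the C-acylated trione is drained as a stabilised dianion. The benzyl ethers secure the rest, since without a phenoxide ortho to the bridge no retro-Michael loss of the chain or scrambling of the bridge can start, and the ring B ketone could reach a chain carbonyl only through an eight-membered ring.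

**Step 13**
Reactants: 20 aspidin dibenzyl ether
Product: 21 aspidin
Conditions: H2 (1 atm), 10% Pd/C, EtOAc, rt
Reagents that add atoms: none
Why: Hydrogenolysis of the two aryl benzyl ethers under neutral conditions should leave the tetrasubstituted enol double bonds and the aryl ketone untouched, and it avoids the base that would scramble the methylene bridge of the free phenol.

**Compound list**
1 | 2,4,6-trihydroxytoluene | Cc1c(O)cc(O)cc1O | starting material
2 | N-methyl-N-[(2,4,6-trihydroxy-3-methylphenyl)methylidene]methanaminium chloride | C[N+](C)=Cc1c(O)cc(O)c(C)c1O.[Cl-] | intermediate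
3 | 2,4,6-trihydroxy-3-methylbenzaldehyde | O=Cc1c(O)cc(O)c(C)c1O | intermediate
4 | 2,6-dihydroxy-4-methoxy-3-methylbenzaldehyde | O=Cc1c(O)cc(OC)c(C)c1O | intermediate
5 | butanoyl chloride | CCCC(=O)Cl | starting material
6 | 3-butanoyl-2,6-dihydroxy-4-methoxy-5-methylbenzaldehyde | O=Cc1c(O)c(C(=O)CCC)c(OC)c(C)c1O | intermediate
7 | 2,6-bis(benzyloxy)-3-butanoyl-4-methoxy-5-methylbenzaldehyde | O=Cc1c(OCc2ccccc2)c(C(=O)CCC)c(OC)c(C)c1OCc1ccccc1 | intermediate
8 | 1-[2,4-bis(benzyloxy)-3-(hydroxymethyl)-6-methoxy-5-methylphenyl]butan-1-one | OCc1c(OCc2ccccc2)c(C(=O)CCC)c(OC)c(C)c1OCc1ccccc1 | intermediate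
9 | 1-[2,4-bis(benzyloxy)-3-(bromomethyl)-6-methoxy-5-methylphenyl]butan-1-one | BrCc1c(OCc2ccccc2)c(C(=O)CCC)c(OC)c(C)c1OCc1ccccc1 | intermediate
10 | methyl 3-oxohexanoate | CCCC(=O)CC(=O)OC | starting material
11 | methyl 2-(2-propyl-1,3-dioxolan-2-yl)acetate | CCCC1(CC(=O)OC)OCCO1 | intermediate
12 | N-methoxy-N-methyl-2-(2-propyl-1,3-dioxolan-2-yl)acetamide | CCCC1(CC(=O)N(C)OC)OCCO1 | intermediate
13 | methyl 2,2-dimethyl-3-oxobutanoate | CC(=O)C(C)(C)C(=O)OC | starting material
14 | lithium 4-methoxy-3,3-dimethyl-4-oxobut-1-en-2-olate | [Li+].C=C([O-])C(C)(C)C(=O)OC | intermediate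
15 | methyl 2,2-dimethyl-3,5-dioxo-6-(2-propyl-1,3-dioxolan-2-yl)hexanoate | COC(=O)C(C)(C)C(=O)CC(=O)CC1(CCC)OCCO1 | intermediate
16 | sodium salt of 15, ionised at C3 | [Na+].COC(=O)C(C)(C)C(=O)[CH-]C(=O)CC1(CCC)OCCO1 | intermediate
17 | methyl 4-{[2,6-bis(benzyloxy)-3-butanoyl-4-methoxy-5-methylphenyl]methyl}-2,2-dimethyl-3,5-dioxo-6-(2-propyl-1,3-dioxolan-2-yl)hexanoate (racemic) | COC(=O)C(C)(C)C(=O)C(Cc1c(OCc2ccccc2)c(C)c(OC)c(C(=O)CCC)c1OCc1ccccc1)C(=O)CC1(CCC)OCCO1 | intermediate
18 | methyl 4-{[2,6-bis(benzyloxy)-3-butanoyl-4-methoxy-5-methylphenyl]methyl}-2,2-dimethyl-3,5,7-trioxodecanoate (racemic) | COC(=O)C(C)(C)C(=O)C(Cc1c(OCc2ccccc2)c(C)c(OC)c(C(=O)CCC)c1OCc1ccccc1)C(=O)CC(=O)CCC | intermediate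
19 | disodium salt of 20 | [Na+].[Na+].CCCC(=O)C1=C([O-])C(Cc2c(OCc3ccccc3)c(C)c(OC)c(C(=O)CCC)c2OCc2ccccc2)=C([O-])C(C)(C)C1=O | intermediate
20 | 2-butanoyl-4-{[2,6-bis(benzyloxy)-3-butanoyl-4-methoxy-5-methylphenyl]methyl}-3,5-dihydroxy-6,6-dimethylcyclohexa-2,4-dien-1-one | CCCC(=O)C1=C(O)C(Cc2c(OCc3ccccc3)c(C)c(OC)c(C(=O)CCC)c2OCc2ccccc2)=C(O)C(C)(C)C1=O | intermediate
21 | aspidin | CCCC(=O)C1=C(O)C(Cc2c(O)c(C)c(OC)c(C(=O)CCC)c2O)=C(O)C(C)(C)C1=O | target

**Step count**
Total step count: 13.
Longest linear sequence: 10 (steps 1–6 and 10–13).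

**Steps most likely to fail**

Step 12. Methoxide may cleave the chain by retro-Claisen attack at the C4 or C2 ketone. Acylation at the C2 enolate oxygen may also outrun closure of C1 onto the hindered ester. The fallback brings ring A in preformed.
- Commercial 1-(2,4,6-trihydroxyphenyl)butan-1-one is C,C-dimethylated (MeI, NaOMe, MeOH) to 2-butanoyl-3,5-dihydroxy-6,6-dimethylcyclohexa-2,4-dien-1-one F1.
- The enolate of this trione (K2CO3, acetone) is C-alkylated at its free ring CH by the benzylic bromide.
- This path sets out from 9 and comes back to the route at 20.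

Step 3. The formyl-deactivated ring may acylate sluggishly, and AlCl3 may strip the methyl ether that ends up ortho to the new ketone. The fallback inverts the order in which the ring substituents are introduced.
- Friedel–Crafts acylation of 1 with 5 (AlCl3) gives 1-(2,4,6-trihydroxy-3-methylphenyl)butan-1-one F2.
- BnBr (2 equiv) and K2CO3 leave only the hindered, chelated hydroxyl between methyl and butanoyl free, giving 1-[4,6-bis(benzyloxy)-2-hydroxy-3-methylphenyl]butan-1-one F3.
- Me2SO4 and K2CO3 in DMF give 1-[4,6-bis(benzyloxy)-2-methoxy-3-methylphenyl]butan-1-one F4.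
- H2 over Pd/C gives 1-(4,6-dihydroxy-2-methoxy-3-methylphenyl)butan-1-one F5.
- Vilsmeier–Haack formylation then takes the single free ring position.
- This path sets out from 1 and comes back to the route at 6.

Step 10. The ambident diketonate may alkylate on oxygen, and substitution at the doubly ortho-substituted benzylic carbon may be slower than decay of the bromide. The fallback replaces substitution by condensation and reduction.
- Knoevenagel condensation of the aldehyde with 15 (piperidinium acetate, toluene, Dean–Stark trap) gives methyl 4-{[2,6-bis(benzyloxy)-3-butanoyl-4-methoxy-5-methylphenyl]methylidene}-2,2-dimethyl-3,5-dioxo-6-(2-propyl-1,3-dioxolan-2-yl)hexanoate F6.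
- The electron-poor double bond of this compound is reduced by conjugate hydride transfer from Hantzsch ester.
- This path sets out from 7, makes steps 5 and 6 unnecessary, and comes back to the route at 17.

**Further compounds**
F1 | step 12 | 2-butanoyl-3,5-dihydroxy-6,6-dimethylcyclohexa-2,4-dien-1-one | CCCC(=O)C1=C(O)C=C(O)C(C)(C)C1=O
F2 | step 3 | 1-(2,4,6-trihydroxy-3-methylphenyl)butan-1-one | CCCC(=O)c1c(O)cc(O)c(C)c1O
F3 | step 3 | 1-[4,6-bis(benzyloxy)-2-hydroxy-3-methylphenyl]butan-1-one | CCCC(=O)c1c(OCc2ccccc2)cc(OCc2ccccc2)c(C)c1O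
F4 | step 3 | 1-[4,6-bis(benzyloxy)-2-methoxy-3-methylphenyl]butan-1-one | CCCC(=O)c1c(OCc2ccccc2)cc(OCc2ccccc2)c(C)c1OC
F5 | step 3 | 1-(4,6-dihydroxy-2-methoxy-3-methylphenyl)butan-1-one | CCCC(=O)c1c(O)cc(O)c(C)c1OC
F6 | step 10 | methyl 4-{[2,6-bis(benzyloxy)-3-butanoyl-4-methoxy-5-methylphenyl]methylidene}-2,2-dimethyl-3,5-dioxo-6-(2-propyl-1,3-dioxolan-2-yl)hexanoate (E/Z mixture) | COC(=O)C(C)(C)C(=O)C(=Cc1c(OCc2ccccc2)c(C)c(OC)c(C(=O)CCC)c1OCc1ccccc1)C(=O)CC1(CCC)OCCO1
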